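**Plan**
1. The last step is hydrogenolysis of fifteen benzyl ethers. Rings are lettered A (2,4,6-trihydroxyphenyl end) to G (3,4,5-trihydroxyphenyl end).
2. Ring A is a benzene-1,3,5-triol whose carbon between two hydroxylated carbons carries the oxygen to ring B. It is therefore a folded 3,5-dioxohexanoate with that oxygen on C4 (ester C1 = the C–OH para to the ether, ketones C3 and C5 = the flanking C–OH). It is cut at the C1–C6 bond (hydroxylated carbon para to the ether / adjacent CH), then at the chain C1–C2 bond (carboxylation) and at the sp3 C4–O bond (alkylation of the ring B phenol).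
3. Each of the other five ether oxygens is cut from the ring that lies nearer ring A, giving a phenol and a bromobenzaldehyde whose formyl group stands for the next phenolic oxygen.
4. Forward: ring G phenol, then five rounds of copper-catalysed O-arylation and Baeyer–Villiger oxidation add rings F, E, D, C and B from three bromoaldehydes (two are used twice). Ring A is then built on the ring B phenol and closed by Claisen folding.
5. Stereochemistry: the target is achiral; the only stereocentre met (C4 of the diketo ester, racemic) disappears on aromatisation.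

Key step: step 19

Remark: the benzaldehydes that open steps 1, 4 and 5 are taken as catalogue chemicals; phenoxides, enolates and keto–enol tautomers are counted as forms of the numbered compounds, not as separate intermediates.

**Route**

Step 1
Reactants: 1 3,4,5-trihydroxybenzaldehyde
Product: 2 3,4,5-tris(benzyloxy)benzaldehyde
Conditions: BnBr (3.3 equiv), K2CO3, DMF, 60 °C
Reagents that add atoms: benzyl bromide, BrCc1ccccc1
Why: Williamson etherification of all three phenols under mild carbonate conditions, which the non-enolisable aldehyde tolerates.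

Step 2
Reactants: 2 3,4,5-tris(benzyloxy)benzaldehyde
Product: 4 3,4,5-tris(benzyloxy)phenol, via aryl formate 3 (not isolated)
Conditions: mCPBA, CH2Cl2, 0 °C to rt; aq. NaHCO3 wash; then K2CO3 (cat.), MeOH–THF, rt
Reagents that add atoms: mCPBA (3-chloroperoxybenzoic acid), OOC(=O)c1cccc(Cl)c1
Why: Baeyer–Villiger oxidation in which the electron-rich aryl group (para benzyloxy) migrates in preference to hydrogen to give formate 3, whose base-catalysed methanolysis frees the phenol (overall a Dakin-type change of ArCHO into ArOH).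

Step 3
Reactants: 2 3,4,5-tris(benzyloxy)benzaldehyde
Product: 5 2-bromo-3,4,5-tris(benzyloxy)benzaldehyde
Conditions: N-bromosuccinimide (1.05 equiv), DMF, rt, dark
Reagents that add atoms: N-bromosuccinimide, O=C1CCC(=O)N1Br
Why: Electrophilic aromatic bromination at one of the two equivalent free positions, each activated by an ortho and a para benzyloxy group, after which crowding and deactivation slow a second substitution.

Step 4
Reactants: 6 3-bromo-4,5-dihydroxybenzaldehyde
Product: 7 3-bromo-4,5-bis(benzyloxy)benzaldehyde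
Conditions: BnBr (2.2 equiv), K2CO3, DMF, 60 °C
Reagents that add atoms: benzyl bromide, BrCc1ccccc1
Why: Williamson etherification of the catechol; the aryl bromide and the aldehyde are inert to K2CO3 in DMF.

Step 5
Reactants: 8 4-bromo-3,5-dimethoxybenzaldehyde
Product: 9 4-bromo-3,5-dihydroxybenzaldehyde
Conditions: BBr3, CH2Cl2, −78 °C to rt; then water
Reagents that add atoms: none
Why: Lewis-acid cleavage of aryl methyl ethers by BBr3 (bromide attack on the O-methyl group of the boron-bound ether), which leaves the aryl bromide and, after aqueous work-up, the aldehyde intact.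

Step 6
Reactants: 9 4-bromo-3,5-dihydroxybenzaldehyde
Product: 10 4-bromo-3,5-bis(benzyloxy)benzaldehyde
Conditions: BnBr (2.2 equiv), K2CO3, DMF, 60 °C
Reagents that add atoms: benzyl bromide, BrCc1ccccc1
Why: Williamson etherification of the two phenols that flank the bromide.

Step 7
Reactants: 4 3,4,5-tris(benzyloxy)phenol; 7 3-bromo-4,5-bis(benzyloxy)benzaldehyde
Product: 11 3,4-bis(benzyloxy)-5-[3,4,5-tris(benzyloxy)phenoxy]benzaldehyde
Conditions: CuI (10 mol%), picolinic acid (20 mol%), K3PO4, DMSO, 90 °C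
Reagents that add atoms: none
Why: Ullmann-type copper-catalysed O-arylation of an unhindered phenol by an aryl bromide that carries one ortho benzyloxy group and an electron-withdrawing formyl group; benzyl ethers and the aldehyde are stable to K3PO4 in DMSO.

Step 8
Reactants: 11 3,4-bis(benzyloxy)-5-[3,4,5-tris(benzyloxy)phenoxy]benzaldehyde
Product: 13 3,4-bis(benzyloxy)-5-[3,4,5-tris(benzyloxy)phenoxy]phenol, via aryl formate 12 (not isolated)
Conditions: mCPBA, CH2Cl2, 0 °C to rt; aq. NaHCO3 wash; then K2CO3 (cat.), MeOH–THF, rt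
Reagents that add atoms: mCPBA (3-chloroperoxybenzoic acid), OOC(=O)c1cccc(Cl)c1
Why: Baeyer–Villiger oxidation with migration of the aryl group that bears a para benzyloxy substituent, then methanolysis of formate 12, as in step 2.

Step 9
Reactants: 13 dimer phenol (rings F and G); 5 2-bromo-3,4,5-tris(benzyloxy)benzaldehyde
Product: 14 3,4,5-tris(benzyloxy)-2-(ArO)benzaldehyde in which ArOH is phenol 13
Conditions: CuI (20 mol%), picolinic acid (40 mol%), K3PO4, DMSO, 100 °C
Reagents that add atoms: none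
Why: Ullmann-type O-arylation in which the ortho formyl group of 5 assists copper insertion into the crowded C–Br bond (the classical ortho-carbonyl effect) and the phenol of 13 has both ortho positions free.

Step 10
Reactants: 14 trimer aldehyde (rings E to G)
Product: 16 3,4,5-tris(benzyloxy)-2-(ArO)phenol in which ArOH is phenol 13, via aryl formate 15 (not isolated)
Conditions: mCPBA, CH2Cl2, 0 °C to rt; aq. NaHCO3 wash; then K2CO3 (cat.), MeOH–THF, rt
Reagents that add atoms: mCPBA (3-chloroperoxybenzoic acid), OOC(=O)c1cccc(Cl)c1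
Why: Baeyer–Villiger oxidation favoured by the ortho aryloxy and para benzyloxy groups of the aldehyde ring, then methanolysis of formate 15.

Step 11
Reactants: 16 trimer phenol (rings E to G); 10 4-bromo-3,5-bis(benzyloxy)benzaldehyde
Product: 17 3,5-bis(benzyloxy)-4-(ArO)benzaldehyde in which ArOH is phenol 16
Conditions: CuI (20 mol%), picolinic acid (40 mol%), K3PO4, DMSO, 105 °C
Reagents that add atoms: none
Why: Ullmann-type O-arylation at a bromide activated by the para formyl group; the two flanking benzyloxy groups make this the most crowded coupling of the route, which is why catalyst loading and temperature are raised.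

Step 12
Reactants: 17 tetramer aldehyde (rings D to G)
Product: 19 3,5-bis(benzyloxy)-4-(ArO)phenol in which ArOH is phenol 16, via aryl formate 18 (not isolated)
Conditions: mCPBA, CH2Cl2, 0 °C to rt; aq. NaHCO3 wash; then K2CO3 (cat.), MeOH–THF, rt
Reagents that add atoms: mCPBA (3-chloroperoxybenzoic acid), OOC(=O)c1cccc(Cl)c1
Why: Baeyer–Villiger oxidation in which the para aryloxy oxygen supports aryl migration, then methanolysis of formate 18.

Step 13
Reactants: 19 tetramer phenol (rings D to G); 5 2-bromo-3,4,5-tris(benzyloxy)benzaldehyde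
Product: 20 3,4,5-tris(benzyloxy)-2-(ArO)benzaldehyde in which ArOH is phenol 19
Conditions: CuI (20 mol%), picolinic acid (40 mol%), K3PO4, DMSO, 100 °C
Reagents that add atoms: none
Why: Ullmann-type O-arylation of the unhindered ring D phenol by the ortho-formyl-activated bromide 5, the same pairing as in step 9.

Step 14
Reactants: 20 pentamer aldehyde (rings C to G)
Product: 22 3,4,5-tris(benzyloxy)-2-(ArO)phenol in which ArOH is phenol 19, via aryl formate 21 (not isolated)
Conditions: mCPBA, CH2Cl2, 0 °C to rt; aq. NaHCO3 wash; then K2CO3 (cat.), MeOH–THF, rt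
Reagents that add atoms: mCPBA (3-chloroperoxybenzoic acid), OOC(=O)c1cccc(Cl)c1
Why: Baeyer–Villiger oxidation and methanolysis of formate 21, as in step 10.

Step 15
Reactants: 22 pentamer phenol (rings C to G); 7 3-bromo-4,5-bis(benzyloxy)benzaldehyde
Product: 23 3,4-bis(benzyloxy)-5-(ArO)benzaldehyde in which ArOH is phenol 22
Conditions: CuI (20 mol%), picolinic acid (40 mol%), K3PO4, DMSO, 100 °C
Reagents that add atoms: none
Why: Ullmann-type O-arylation as in step 7, now with a phenol that has one ortho aryloxy group.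

Step 16
Reactants: 23 hexamer aldehyde (rings B to G)
Product: 25 3,4-bis(benzyloxy)-5-(ArO)phenol in which ArOH is phenol 22, via aryl formate 24 (not isolated)
Conditions: mCPBA, CH2Cl2, 0 °C to rt; aq. NaHCO3 wash; then K2CO3 (cat.), MeOH–THF, rt
Reagents that add atoms: mCPBA (3-chloroperoxybenzoic acid), OOC(=O)c1cccc(Cl)c1
Why: Baeyer–Villiger oxidation and methanolysis of formate 24, as in step 8, giving the ring B phenol with both ortho positions free.

Step 17
Reactants: 25 hexamer phenol (rings B to G); 26 3-chloropentane-2,4-dione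
Product: 27 3-(ArO)pentane-2,4-dione in which ArOH is phenol 25
Conditions: Cs2CO3, acetone, 50 °C
Reagents that add atoms: none
Why: Williamson-type SN2 O-alkylation of the phenoxide by the α-chloro-1,3-diketone, a standard route to 3-aryloxypentane-2,4-diones, which places the ring B oxygen on the future ring A carbon without any arene coupling.

Step 18
Reactants: 27 3-(ArO)pentane-2,4-dione; 28 dimethyl carbonate
Product: 29 methyl 4-(ArO)-3,5-dioxohexanoate in which ArOH is phenol 25 (racemic at C4)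
Conditions: LiN(iPr)2 (3 equiv), THF, −78 to 0 °C; then 28, −78 °C to rt; 1 M HCl
Reagents that add atoms: none
Why: Terminal C-acylation of a 1,3-diketone dianion: the first equivalent of amide forms the enolate, the second removes a methyl proton, and the more basic terminal carbanion attacks dimethyl carbonate while the third equivalent absorbs the acidic β-keto ester formed; the two methyl groups are equivalent, so only one regioisomer can arise.

Step 19
Reactants: 29 methyl 4-(ArO)-3,5-dioxohexanoate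
Product: 30 2-(ArO)benzene-1,3,5-triol in which ArOH is phenol 25 (rings A to G)
Conditions: LiN(SiMe3)2 (5 equiv), THF, −78 to 60 °C; then 1 M HCl
Reagents that add atoms: none
Why: Intramolecular Claisen (Dieckmann-type) condensation of a triketide: LiN(SiMe3)2 first forms the dienolate at C2 and C4, then reversibly removes a proton from the C6 methyl group, and this terminal carbanion adds to the C1 ester carbonyl; methoxide leaves and the 2-aryloxycyclohexane-1,3,5-trione is deprotonated at once and appears as the benzene-1,3,5-triol after acidification. The closest known reactions are the base-induced folding of 3,5-dioxohexanoate and 3,5,7-trioxoalkanoate esters to phloroglucinols and the closure of 5-oxohexanoates to cyclohexane-1,3-diones. Ring A closes in a 6-(enolendo)-exo-trig mode by the single C6–C1 bond, which in the product joins a ring CH carbon to the hydroxylated carbon para to the ether oxygen. No stereocentre is created, and the racemic C4 centre of 29 is lost on aromatisation. The selectivity needed is C-acylation by C6 over O-acylation by the C5 enolate oxygen (closure to a pyran-2-one) and over retro-Claisen loss of an acyl group. Substrate and base together should secure it: C4 bears the aryloxy group and a single hydrogen, so once C2 and C4 are deprotonated the only carbon nucleophile that can still be generated is C6, lithium chelation of the two 1,3-dicarbonyl units folds the chain so that C6 lies next to C1, the silylamide cannot add to the carbonyl groups, and the aromatic triphenoxide is an irreversible sink whereas a pyranone could be reopened by the methoxide set free.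

Step 20
Reactants: 30 2-(ArO)benzene-1,3,5-triol (fifteen benzyl ethers)
Product: 31 CNP0137585.0 (target)
Conditions: H2 (1 atm), 10% Pd/C, THF–MeOH, rt; filtration and concentration under argon
Reagents that add atoms: none
Why: Heterogeneous palladium-catalysed hydrogenolysis cleaves the fifteen benzylic C–O bonds while diaryl ether bonds and arenes are untouched at 1 atm, and the oxidation-prone polyphenol is kept under argon.

**Compound list**

1 | 3,4,5-trihydroxybenzaldehyde | O=Cc1cc(O)c(O)c(O)c1 | starting material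
2 | 3,4,5-tris(benzyloxy)benzaldehyde | O=Cc1cc(OCc9ccccc9)c(OCc9ccccc9)c(OCc9ccccc9)c1 | intermediate
3 | 3,4,5-tris(benzyloxy)phenyl formate | O=COc1cc(OCc9ccccc9)c(OCc9ccccc9)c(OCc9ccccc9)c1 | intermediate
4 | 3,4,5-tris(benzyloxy)phenol (ring G) | Oc1cc(OCc9ccccc9)c(OCc9ccccc9)c(OCc9ccccc9)c1 | intermediate
5 | 2-bromo-3,4,5-tris(benzyloxy)benzaldehyde (block for rings E and C) | O=Cc1cc(OCc9ccccc9)c(OCc9ccccc9)c(OCc9ccccc9)c1Br | intermediate
6 | 3-bromo-4,5-dihydroxybenzaldehyde | O=Cc1cc(O)c(O)c(Br)c1 | starting material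
7 | 3-bromo-4,5-bis(benzyloxy)benzaldehyde (block for rings F and B) | O=Cc1cc(OCc9ccccc9)c(OCc9ccccc9)c(Br)c1 | intermediate
8 | 4-bromo-3,5-dimethoxybenzaldehyde | COc1cc(C=O)cc(OC)c1Br | starting material
9 | 4-bromo-3,5-dihydroxybenzaldehyde | O=Cc1cc(O)c(Br)c(O)c1 | intermediate
10 | 4-bromo-3,5-bis(benzyloxy)benzaldehyde (block for ring D) | O=Cc1cc(OCc9ccccc9)c(Br)c(OCc9ccccc9)c1 | intermediate
11 | 3,4-bis(benzyloxy)-5-[3,4,5-tris(benzyloxy)phenoxy]benzaldehyde (rings F and G) | O=Cc6cc(OCc9ccccc9)c(OCc9ccccc9)c(Oc7cc(OCc9ccccc9)c(OCc9ccccc9)c(OCc9ccccc9)c7)c6 | intermediate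
12 | 3,4-bis(benzyloxy)-5-[3,4,5-tris(benzyloxy)phenoxy]phenyl formate | O=COc6cc(OCc9ccccc9)c(OCc9ccccc9)c(Oc7cc(OCc9ccccc9)c(OCc9ccccc9)c(OCc9ccccc9)c7)c6 | intermediate
13 | 3,4-bis(benzyloxy)-5-[3,4,5-tris(benzyloxy)phenoxy]phenol | Oc6cc(OCc9ccccc9)c(OCc9ccccc9)c(Oc7cc(OCc9ccccc9)c(OCc9ccccc9)c(OCc9ccccc9)c7)c6 | intermediate
14 | 3,4,5-tris(benzyloxy)-2-(ArO)benzaldehyde in which ArOH is phenol 13 (rings E to G) | O=Cc5cc(OCc9ccccc9)c(OCc9ccccc9)c(OCc9ccccc9)c5Oc6cc(OCc9ccccc9)c(OCc9ccccc9)c(Oc7cc(OCc9ccccc9)c(OCc9ccccc9)c(OCc9ccccc9)c7)c6 | intermediate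
15 | 3,4,5-tris(benzyloxy)-2-(ArO)phenyl formate in which ArOH is phenol 13 | O=COc5cc(OCc9ccccc9)c(OCc9ccccc9)c(OCc9ccccc9)c5Oc6cc(OCc9ccccc9)c(OCc9ccccc9)c(Oc7cc(OCc9ccccc9)c(OCc9ccccc9)c(OCc9ccccc9)c7)c6 | intermediate
16 | 3,4,5-tris(benzyloxy)-2-(ArO)phenol in which ArOH is phenol 13 | Oc5cc(OCc9ccccc9)c(OCc9ccccc9)c(OCc9ccccc9)c5Oc6cc(OCc9ccccc9)c(OCc9ccccc9)c(Oc7cc(OCc9ccccc9)c(OCc9ccccc9)c(OCc9ccccc9)c7)c6 | intermediate
17 | 3,5-bis(benzyloxy)-4-(ArO)benzaldehyde in which ArOH is phenol 16 (rings D to G) | O=Cc4cc(OCc9ccccc9)c(Oc5cc(OCc9ccccc9)c(OCc9ccccc9)c(OCc9ccccc9)c5Oc6cc(OCc9ccccc9)c(OCc9ccccc9)c(Oc7cc(OCc9ccccc9)c(OCc9ccccc9)c(OCc9ccccc9)c7)c6)c(OCc9ccccc9)c4 | intermediate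
18 | 3,5-bis(benzyloxy)-4-(ArO)phenyl formate in which ArOH is phenol 16 | O=COc4cc(OCc9ccccc9)c(Oc5cc(OCc9ccccc9)c(OCc9ccccc9)c(OCc9ccccc9)c5Oc6cc(OCc9ccccc9)c(OCc9ccccc9)c(Oc7cc(OCc9ccccc9)c(OCc9ccccc9)c(OCc9ccccc9)c7)c6)c(OCc9ccccc9)c4 | intermediate
19 | 3,5-bis(benzyloxy)-4-(ArO)phenol in which ArOH is phenol 16 | Oc4cc(OCc9ccccc9)c(Oc5cc(OCc9ccccc9)c(OCc9ccccc9)c(OCc9ccccc9)c5Oc6cc(OCc9ccccc9)c(OCc9ccccc9)c(Oc7cc(OCc9ccccc9)c(OCc9ccccc9)c(OCc9ccccc9)c7)c6)c(OCc9ccccc9)c4 | intermediate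
20 | 3,4,5-tris(benzyloxy)-2-(ArO)benzaldehyde in which ArOH is phenol 19 (rings C to G) | O=Cc3cc(OCc9ccccc9)c(OCc9ccccc9)c(OCc9ccccc9)c3Oc4cc(OCc9ccccc9)c(Oc5cc(OCc9ccccc9)c(OCc9ccccc9)c(OCc9ccccc9)c5Oc6cc(OCc9ccccc9)c(OCc9ccccc9)c(Oc7cc(OCc9ccccc9)c(OCc9ccccc9)c(OCc9ccccc9)c7)c6)c(OCc9ccccc9)c4 | intermediate
21 | 3,4,5-tris(benzyloxy)-2-(ArO)phenyl formate in which ArOH is phenol 19 | O=COc3cc(OCc9ccccc9)c(OCc9ccccc9)c(OCc9ccccc9)c3Oc4cc(OCc9ccccc9)c(Oc5cc(OCc9ccccc9)c(OCc9ccccc9)c(OCc9ccccc9)c5Oc6cc(OCc9ccccc9)c(OCc9ccccc9)c(Oc7cc(OCc9ccccc9)c(OCc9ccccc9)c(OCc9ccccc9)c7)c6)c(OCc9ccccc9)c4 | intermediate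
22 | 3,4,5-tris(benzyloxy)-2-(ArO)phenol in which ArOH is phenol 19 | Oc3cc(OCc9ccccc9)c(OCc9ccccc9)c(OCc9ccccc9)c3Oc4cc(OCc9ccccc9)c(Oc5cc(OCc9ccccc9)c(OCc9ccccc9)c(OCc9ccccc9)c5Oc6cc(OCc9ccccc9)c(OCc9ccccc9)c(Oc7cc(OCc9ccccc9)c(OCc9ccccc9)c(OCc9ccccc9)c7)c6)c(OCc9ccccc9)c4 | intermediate
23 | 3,4-bis(benzyloxy)-5-(ArO)benzaldehyde in which ArOH is phenol 22 (rings B to G) | O=Cc2cc(OCc9ccccc9)c(OCc9ccccc9)c(Oc3cc(OCc9ccccc9)c(OCc9ccccc9)c(OCc9ccccc9)c3Oc4cc(OCc9ccccc9)c(Oc5cc(OCc9ccccc9)c(OCc9ccccc9)c(OCc9ccccc9)c5Oc6cc(OCc9ccccc9)c(OCc9ccccc9)c(Oc7cc(OCc9ccccc9)c(OCc9ccccc9)c(OCc9ccccc9)c7)c6)c(OCc9ccccc9)c4)c2 | intermediate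
24 | 3,4-bis(benzyloxy)-5-(ArO)phenyl formate in which ArOH is phenol 22 | O=COc2cc(OCc9ccccc9)c(OCc9ccccc9)c(Oc3cc(OCc9ccccc9)c(OCc9ccccc9)c(OCc9ccccc9)c3Oc4cc(OCc9ccccc9)c(Oc5cc(OCc9ccccc9)c(OCc9ccccc9)c(OCc9ccccc9)c5Oc6cc(OCc9ccccc9)c(OCc9ccccc9)c(Oc7cc(OCc9ccccc9)c(OCc9ccccc9)c(OCc9ccccc9)c7)c6)c(OCc9ccccc9)c4)c2 | intermediate
25 | 3,4-bis(benzyloxy)-5-(ArO)phenol in which ArOH is phenol 22 (hexamer phenol, free OH on ring B) | Oc2cc(OCc9ccccc9)c(OCc9ccccc9)c(Oc3cc(OCc9ccccc9)c(OCc9ccccc9)c(OCc9ccccc9)c3Oc4cc(OCc9ccccc9)c(Oc5cc(OCc9ccccc9)c(OCc9ccccc9)c(OCc9ccccc9)c5Oc6cc(OCc9ccccc9)c(OCc9ccccc9)c(Oc7cc(OCc9ccccc9)c(OCc9ccccc9)c(OCc9ccccc9)c7)c6)c(OCc9ccccc9)c4)c2 | intermediate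
26 | 3-chloropentane-2,4-dione | CC(=O)C(Cl)C(C)=O | starting material
27 | 3-(ArO)pentane-2,4-dione in which ArOH is phenol 25 | CC(=O)C(Oc2cc(OCc9ccccc9)c(OCc9ccccc9)c(Oc3cc(OCc9ccccc9)c(OCc9ccccc9)c(OCc9ccccc9)c3Oc4cc(OCc9ccccc9)c(Oc5cc(OCc9ccccc9)c(OCc9ccccc9)c(OCc9ccccc9)c5Oc6cc(OCc9ccccc9)c(OCc9ccccc9)c(Oc7cc(OCc9ccccc9)c(OCc9ccccc9)c(OCc9ccccc9)c7)c6)c(OCc9ccccc9)c4)c2)C(C)=O | intermediate
28 | dimethyl carbonate | COC(=O)OC | starting material
29 | methyl 4-(ArO)-3,5-dioxohexanoate in which ArOH is phenol 25 (racemic at C4) | COC(=O)CC(=O)C(Oc2cc(OCc9ccccc9)c(OCc9ccccc9)c(Oc3cc(OCc9ccccc9)c(OCc9ccccc9)c(OCc9ccccc9)c3Oc4cc(OCc9ccccc9)c(Oc5cc(OCc9ccccc9)c(OCc9ccccc9)c(OCc9ccccc9)c5Oc6cc(OCc9ccccc9)c(OCc9ccccc9)c(Oc7cc(OCc9ccccc9)c(OCc9ccccc9)c(OCc9ccccc9)c7)c6)c(OCc9ccccc9)c4)c2)C(C)=O | intermediate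
30 | 2-(ArO)benzene-1,3,5-triol in which ArOH is phenol 25 (rings A to G, fifteen benzyl ethers) | Oc1cc(O)c(Oc2cc(OCc9ccccc9)c(OCc9ccccc9)c(Oc3cc(OCc9ccccc9)c(OCc9ccccc9)c(OCc9ccccc9)c3Oc4cc(OCc9ccccc9)c(Oc5cc(OCc9ccccc9)c(OCc9ccccc9)c(OCc9ccccc9)c5Oc6cc(OCc9ccccc9)c(OCc9ccccc9)c(Oc7cc(OCc9ccccc9)c(OCc9ccccc9)c(OCc9ccccc9)c7)c6)c(OCc9ccccc9)c4)c2)c(O)c1 | intermediate
31 | CNP0137585.0, 2-{3,4-dihydroxy-5-[3,4,5-trihydroxy-2-(3,5-dihydroxy-4-{3,4,5-trihydroxy-2-[3,4-dihydroxy-5-(3,4,5-trihydroxyphenoxy)phenoxy]phenoxy}phenoxy)phenoxy]phenoxy}benzene-1,3,5-triol | Oc1cc(O)c(Oc2cc(O)c(O)c(Oc3cc(O)c(O)c(O)c3Oc3cc(O)c(Oc4cc(O)c(O)c(O)c4Oc4cc(O)c(O)c(Oc5cc(O)c(O)c(O)c5)c4)c(O)c3)c2)c(O)c1 | target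

**Step count**

Total step count: 20.
Longest linear sequence: 16 steps (steps 1, 2 and 7 to 20).

**Steps most likely to fail**

Step 19, Claisen folding on a late intermediate. The third deprotonation may not be reached, or the chain may close through oxygen to a pyran-2-one, or it may shed an acyl group by retro-Claisen cleavage. The fallback gives up the de novo ring and appends ring A by the same iterative chemistry as the other rings. It sets out from hexamer phenol 25 and returns to the route at target 31. Copper-catalysed O-arylation of 25 with bromoaldehyde 10 (conditions of step 11; the phenol here has both ortho positions free) would give the heptamer aldehyde F1. mCPBA and then methanolysis would convert it, through the heptamer formate F2, into the heptamer phenol F3, in which ring A carries a free 4-hydroxyl and two benzyloxy groups. Hydrogenolysis of its seventeen benzyl ethers under the conditions of step 20 would give 31.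

Step 18, carboxylation of the diketone dianion. The dianion may form incompletely, the product may protonate unreacted dianion, both methyl groups may be carboxylated, or base may deacetylate the diketone. The fallback builds the chain from the ester end. It sets out from 25 and returns at 29, so that 27 is bypassed. O-Alkylation of 25 with methyl 4-chloro-3-oxobutanoate (K2CO3, acetone) would give the aryloxyacetoacetate F4. Its dianion at C2 and C4 (LiN(iPr)2, THF, −78 to 0 °C) would be acetylated at C4 by N-methoxy-N-methylacetamide to give 29.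

Step 11, O-arylation at the bromide flanked by two benzyloxy groups. Activation of the doubly ortho-substituted C–Br bond may be so slow that protodebromination and decomposition of the phenoxide take over. The fallback replaces the copper manifold by palladium-catalysed Buchwald–Hartwig etherification. This runs by oxidative addition to the electron-poor C–Br bond and ligand-driven C–O reductive elimination, and it is known to accept aryl bromides with two ortho substituents. It sets out from 16 (with 10) and returns at 17: Pd(OAc)2, 2-di-tert-butylphosphino-2′,4′,6′-triisopropylbiphenyl, K3PO4, toluene, 100 °C. It makes no new compound (F0).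

**Further compounds**

F1 | step 19 | heptamer aldehyde, 3,5-bis(benzyloxy)-4-(ArO)benzaldehyde in which ArOH is phenol 25 | O=Cc1cc(OCc9ccccc9)c(Oc2cc(OCc9ccccc9)c(OCc9ccccc9)c(Oc3cc(OCc9ccccc9)c(OCc9ccccc9)c(OCc9ccccc9)c3Oc4cc(OCc9ccccc9)c(Oc5cc(OCc9ccccc9)c(OCc9ccccc9)c(OCc9ccccc9)c5Oc6cc(OCc9ccccc9)c(OCc9ccccc9)c(Oc7cc(OCc9ccccc9)c(OCc9ccccc9)c(OCc9ccccc9)c7)c6)c(OCc9ccccc9)c4)c2)c(OCc9ccccc9)c1
F2 | step 19 | heptamer formate, 3,5-bis(benzyloxy)-4-(ArO)phenyl formate in which ArOH is phenol 25 | O=COc1cc(OCc9ccccc9)c(Oc2cc(OCc9ccccc9)c(OCc9ccccc9)c(Oc3cc(OCc9ccccc9)c(OCc9ccccc9)c(OCc9ccccc9)c3Oc4cc(OCc9ccccc9)c(Oc5cc(OCc9ccccc9)c(OCc9ccccc9)c(OCc9ccccc9)c5Oc6cc(OCc9ccccc9)c(OCc9ccccc9)c(Oc7cc(OCc9ccccc9)c(OCc9ccccc9)c(OCc9ccccc9)c7)c6)c(OCc9ccccc9)c4)c2)c(OCc9ccccc9)c1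
F3 | step 19 | heptamer phenol, 3,5-bis(benzyloxy)-4-(ArO)phenol in which ArOH is phenol 25 | Oc1cc(OCc9ccccc9)c(Oc2cc(OCc9ccccc9)c(OCc9ccccc9)c(Oc3cc(OCc9ccccc9)c(OCc9ccccc9)c(OCc9ccccc9)c3Oc4cc(OCc9ccccc9)c(Oc5cc(OCc9ccccc9)c(OCc9ccccc9)c(OCc9ccccc9)c5Oc6cc(OCc9ccccc9)c(OCc9ccccc9)c(Oc7cc(OCc9ccccc9)c(OCc9ccccc9)c(OCc9ccccc9)c7)c6)c(OCc9ccccc9)c4)c2)c(OCc9ccccc9)c1
F4 | step 18 | aryloxyacetoacetate, methyl 4-(ArO)-3-oxobutanoate in which ArOH is phenol 25 | COC(=O)CC(=O)COc2cc(OCc9ccccc9)c(OCc9ccccc9)c(Oc3cc(OCc9ccccc9)c(OCc9ccccc9)c(OCc9ccccc9)c3Oc4cc(OCc9ccccc9)c(Oc5cc(OCc9ccccc9)c(OCc9ccccc9)c(OCc9ccccc9)c5Oc6cc(OCc9ccccc9)c(OCc9ccccc9)c(Oc7cc(OCc9ccccc9)c(OCc9ccccc9)c(OCc9ccccc9)c7)c6)c(OCc9ccccc9)c4)c2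
F0 | step 11 | none | none
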